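## Retrosynthetic overview

1. Ester C–O bond: target ⇒ eudesm-4(15)-en-6-ol 9 + (E)-4-acetoxycinnamic acid 10.
2. C5–C10 bond (proton-initiated transannular cation–olefin cyclisation, as germacradienol → eudesmane in the plant): 9 ⇒ ten-membered dienol 8. This one event creates both six-membered rings and sets C5 and C10.
3. C6–C7 bond (= farnesyl C1–C10, the farnesyl diphosphate → germacrene ring closure, here with reversed polarity): 8 ⇒ trienol 7 ⇒ acyclic 12-chlorofarnesal 6, by a ligand-controlled enantioselective allylchromium macrocyclisation that sets C6 and C7.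
4. 6 ⇒ (2E,6E)-farnesol 1 by terminal allylic oxidation, chlorination and C1 oxidation.
5. Ring order: ten-membered carbocycle first (step 6), then both cyclohexane rings at once (step 8).

Numbering: farnesane numbering for 1–6; germacrane/eudesmane numbering for 7–12 (C6 carries the oxygen, C7 the C3 side chain, C10 the angular methyl). α/β refer to the usual eudesmane drawing with the C10 methyl β.

Assumption: the enantiomer of the chiral ligand L* used in step 6 is the one that a small test run (Mosher ester analysis of 7) shows to give the (6R,7S) alcohol; the sense of induction cannot be predicted with certainty.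

## Route

Step 1
Reactants: 1 (2E,6E)-farnesol
Product: 2 (2E,6E)-farnesyl acetate
Conditions: Ac2O, pyridine, DMAP (cat.), CH2Cl2, 0 °C → rt
Reagents that add atoms: acetic anhydride, CC(=O)OC(C)=O
Why: DMAP-catalysed acetylation (nucleophilic acyl substitution) masks the C1 alcohol and deactivates the 2,3-olefin so that the next oxidation is confined to the far end of the chain; no stereocentre is formed.

Step 2
Reactants: 2 (2E,6E)-farnesyl acetate
Product: 3 (2E,6E,10E)-12-hydroxyfarnesyl acetate
Conditions: SeO2 (0.3 equiv), t-BuOOH (70% aq., 3 equiv), salicylic acid (0.1 equiv), CH2Cl2, rt, 24 h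
Reagents that add atoms: tert-butyl hydroperoxide, CC(C)(C)OO (its oxygen is passed on through catalytic selenium dioxide, O=[Se]=O)
Why: Catalytic SeO2/t-BuOOH allylic oxidation (ene reaction then [2,3]-sigmatropic shift) attacks the most electron-rich, least hindered terminal olefin and gives the (E)-CH2OH group, the E geometry following from the [2,3] shift.

Step 3
Reactants: 3 (2E,6E,10E)-12-hydroxyfarnesyl acetate
Product: 4 (2E,6E,10E)-12-chlorofarnesyl acetate
Conditions: PPh3 (1.3 equiv), CCl4, reflux, 1 h
Reagents that add atoms: carbon tetrachloride, ClC(Cl)(Cl)Cl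
Why: Appel chlorination replaces the primary allylic hydroxyl by chloride through SN2 at C12 without allylic transposition or loss of olefin geometry, and leaves the acetate alone.

Step 4
Reactants: 4 (2E,6E,10E)-12-chlorofarnesyl acetate
Product: 5 (2E,6E,10E)-12-chlorofarnesol
Conditions: K2CO3 (0.2 equiv), MeOH, 0 °C, 1 h
Reagents that add atoms: none
Why: Base-catalysed transesterification (methanolysis) of the acetate is much faster at 0 °C than displacement of the primary allylic chloride by the low concentration of methoxide.

Step 5
Reactants: 5 (2E,6E,10E)-12-chlorofarnesol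
Product: 6 (2E,6E,10E)-12-chlorofarnesal
Conditions: MnO2 (15 equiv), CH2Cl2, rt
Reagents that add atoms: none
Why: MnO2 oxidation is specific for allylic alcohols, stops at the enal, keeps the 2E geometry and does not touch the allylic chloride.

Step 6
Reactants: 6 (2E,6E,10E)-12-chlorofarnesal
Product: 7 (6R,7S)-germacra-1(10)E,4E,11-trien-6-ol
Conditions: CrCl2 (4 equiv), chiral oxazoline–sulfonamide ligand L* (Kishi type, 4.4 equiv), Et3N (4.4 equiv), THF, rt, 1 h; then 6 by syringe pump over 16 h (final 2 mM), rt; pH 8 aqueous work-up; Et3N-deactivated silica, below 25 °C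
Reagents that add atoms: none
Why: Proposed new method: two ligated Cr(II) reduce the allylic chloride to an (E)-allylchromium(III) that adds through its γ-carbon (farnesyl C10) to the enal carbonyl in a closed chair Zimmerman–Traxler transition state, which gives the anti (6,7-trans) alcohol, while the chiral ligand on chromium selects the carbonyl face and so fixes C6 (R) and C7 (S) in an achiral substrate; the closest known reactions are the ligand-controlled asymmetric Nozaki–Hiyama–Kishi allylation of aldehydes (intermolecular) and the racemic CrCl2-mediated closure of ω-haloallyl farnesal derivatives to ten-membered germacrane rings.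

Step 7
Reactants: 7 (6R,7S)-germacra-1(10)E,4E,11-trien-6-ol
Product: 8 (6S,7S)-germacra-1(10)E,4E-dien-6-ol
Conditions: H2 (1 atm), RhCl(PPh3)3 (5 mol %), benzene, rt
Reagents that add atoms: none
Why: Homogeneous hydrogenation with Wilkinson's catalyst reduces the unhindered 1,1-disubstituted isopropenyl olefin much faster than the two trisubstituted ring olefins, and is placed here because after cyclisation the exocyclic methylene could no longer be told apart; C6 and C7 are untouched (the C6 descriptor changes only through CIP priorities).

Step 8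
Reactants: 8 (6S,7S)-germacra-1(10)E,4E-dien-6-ol
Product: 9 (5S,6S,7S,10R)-eudesm-4(15)-en-6-ol
Conditions: CSA (10 mol %), CH2Cl2, −20 °C, 30 min; Et3N quench
Reagents that add atoms: none
Why: Proton-initiated transannular cation–olefin cyclisation: C1 is protonated, the C4=C5 olefin adds to the C10 cation through the crossed chair–chair conformer with 6-OH and 7-iPr pseudo-equatorial, which sets the 10β-methyl and 5α-hydrogen (trans-decalin, 10R,5S), and the C4 cation loses a C15 proton, for which the neighbouring equatorial 6-oxygen is the nearest base, to give the exocyclic methylene.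

Step 9
Reactants: 9 (5S,6S,7S,10R)-eudesm-4(15)-en-6-ol; 10 (E)-4-acetoxycinnamic acid
Product: 12 (5S,6S,7S,10R)-eudesm-4(15)-en-6-yl (E)-4-hydroxycinnamate (target), via O-acetyl ester 11 (not isolated)
Conditions: 10 (2 equiv), DCC (2.2 equiv), DMAP (0.5 equiv), CH2Cl2, rt; then pyrrolidine (5 equiv), 0 °C → rt, 30 min
Reagents that add atoms: (E)-4-acetoxycinnamic acid (compound 10), CC(=O)Oc1ccc(/C=C/C(=O)O)cc1
Why: Steglich esterification acylates the equatorial secondary alcohol with retention at C6, and pyrrolidine then aminolyses only the aryl acetate (phenoxide is a far better leaving group than the hindered alkoxide), which frees the phenol without touching the cinnamate ester or its E-olefin.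

## Compound list

1 | (2E,6E)-farnesol | CC(C)=CCC/C(C)=C/CC/C(C)=C/CO | starting material
2 | (2E,6E)-farnesyl acetate | CC(C)=CCC/C(C)=C/CC/C(C)=C/COC(C)=O | intermediate
3 | (2E,6E,10E)-12-hydroxyfarnesyl acetate | OC/C(C)=C/CC/C(C)=C/CC/C(C)=C/COC(C)=O | intermediate
4 | (2E,6E,10E)-12-chlorofarnesyl acetate | ClC/C(C)=C/CC/C(C)=C/CC/C(C)=C/COC(C)=O | intermediate
5 | (2E,6E,10E)-12-chlorofarnesol | ClC/C(C)=C/CC/C(C)=C/CC/C(C)=C/CO | intermediate
6 | (2E,6E,10E)-12-chlorofarnesal | ClC/C(C)=C/CC/C(C)=C/CC/C(C)=C/C=O | intermediate
7 | (6R,7S)-germacra-1(10)E,4E,11-trien-6-ol [(1R,2E,6E,10S)-3,7-dimethyl-10-(prop-1-en-2-yl)cyclodeca-2,6-dien-1-ol] | C/C1=C\CC/C(C)=C/[C@@H](O)[C@H](C(C)=C)CC1 | intermediate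
8 | (6S,7S)-germacra-1(10)E,4E-dien-6-ol [(1S,2E,6E,10S)-3,7-dimethyl-10-(propan-2-yl)cyclodeca-2,6-dien-1-ol] | C/C1=C\CC/C(C)=C/[C@@H](O)[C@H](C(C)C)CC1 | intermediate
9 | (5S,6S,7S,10R)-eudesm-4(15)-en-6-ol [(1S,2S,4aR,8aS)-4a-methyl-8-methylidene-2-(propan-2-yl)decahydronaphthalen-1-ol; 5α-H, 6α-OH, 7β-iPr, 10β-Me] | C=C1CCC[C@]2(C)CC[C@@H](C(C)C)[C@H](O)[C@@H]12 | intermediate
10 | (E)-4-acetoxycinnamic acid | CC(=O)Oc1ccc(/C=C/C(=O)O)cc1 | starting material
11 | (5S,6S,7S,10R)-eudesm-4(15)-en-6-yl (E)-4-acetoxycinnamate | C=C1CCC[C@]2(C)CC[C@@H](C(C)C)[C@H](OC(=O)/C=C/c3ccc(OC(C)=O)cc3)[C@@H]12 | intermediate (not isolated)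
12 | (5S,6S,7S,10R)-eudesm-4(15)-en-6-yl (E)-4-hydroxycinnamate | C=C1CCC[C@]2(C)CC[C@@H](C(C)C)[C@H](OC(=O)/C=C/c3ccc(O)cc3)[C@@H]12 | target

## Step count and risks

Total step count: 9. Longest linear sequence: 9 steps (1 → 12); compound 10 is bought.

The three steps most likely to fail:

Step 6 (enantioselective macrocyclisation). Catalyst control of absolute configuration in a ten-membered ring closure is without direct precedent, and both the ee and the cyclisation yield are uncertain. The fallback sets out from 6 and closes the ring without the chiral ligand (CrCl2, THF, high dilution). This reliably gives the anti alcohol but as the racemate, that is 7 together with its enantiomer (6S,7R)-germacra-1(10)E,4E,11-trien-6-ol F1. Enzymatic kinetic resolution (Burkholderia cepacia lipase or CAL-B, vinyl acetate, MTBE, rt) should then, by Kazlauskas' rule, acylate the (6R) enantiomer to (6R,7S)-germacra-1(10)E,4E,11-trien-6-yl acetate F2. F2 is separated from unreacted F1 and methanolysed (K2CO3, MeOH, 0 °C), which comes back to the route at 7. Should the enzyme prefer the other enantiomer, 7 is simply the recovered alcohol.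

Step 7 (selective hydrogenation). The strained E-olefins of the ten-membered ring may be reduced or isomerised along with the isopropenyl group, and 7 and 8 are sensitive to acid and heat. The fallback sets out from 7 and changes the order of events. Hydrative transannular cyclisation (TsOH cat., acetone–H2O, 0 °C) traps the C4 cation with water from the α face, away from the axial C10 methyl, and gives eudesm-11-ene-4α,6α-diol F3. Its isopropenyl group is now the only olefin and is hydrogenated without any selectivity problem (H2, Pd/C, EtOAc) to eudesmane-4α,6α-diol F4. The secondary hydroxyl alone is esterified with 10 (DCC, DMAP) to 4α-hydroxyeudesman-6α-yl (E)-4-acetoxycinnamate F5. Anti-elimination of the equatorial tertiary alcohol (SOCl2, pyridine, 0 °C), which has only the C15 hydrogens antiperiplanar, gives the exocyclic olefin and comes back to the route at 11, which is deacetylated with pyrrolidine as in step 9.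

Step 8 (position of the new olefin). The C4 cation can also lose a proton from C3 or C5, so endocyclic isomers may dominate over the wanted 4(15)-ene. The fallback sets out from 8 and runs the cyclisation without regard to olefin position (TsOH, CH2Cl2, rt), which gives mainly the endocyclic isomer eudesm-3-en-6α-ol F6. Xylene-sensitised irradiation in i-PrOH (Kropp–Marshall photoisomerisation) then protonates only the endocyclic olefin through its twisted excited state and funnels it into the photostable exocyclic isomer, which comes back to the route at 9.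

## Further compounds

F1 | step 6 | (6S,7R)-germacra-1(10)E,4E,11-trien-6-ol | C/C1=C\CC/C(C)=C/[C@H](O)[C@@H](C(C)=C)CC1
F2 | step 6 | (6R,7S)-germacra-1(10)E,4E,11-trien-6-yl acetate | C/C1=C\CC/C(C)=C/[C@@H](OC(C)=O)[C@H](C(C)=C)CC1
F3 | step 7 | eudesm-11-ene-4α,6α-diol (4β-Me, 5α-H, 7α-H, 10β-Me) | C[C@@]1(O)CCC[C@]2(C)CC[C@@H](C(C)=C)[C@H](O)[C@@H]12
F4 | step 7 | eudesmane-4α,6α-diol (4β-Me, 5α-H, 7α-H, 10β-Me) | C[C@@]1(O)CCC[C@]2(C)CC[C@@H](C(C)C)[C@H](O)[C@@H]12
F5 | step 7 | 4α-hydroxyeudesman-6α-yl (E)-4-acetoxycinnamate | C[C@@]1(O)CCC[C@]2(C)CC[C@@H](C(C)C)[C@H](OC(=O)/C=C/c3ccc(OC(C)=O)cc3)[C@@H]12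
F6 | step 8 | eudesm-3-en-6α-ol (5α-H, 7α-H, 10β-Me) | CC1=CCC[C@]2(C)CC[C@@H](C(C)C)[C@H](O)[C@@H]12
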